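The route rests on cutting the oxepane ring (O4, C2, C34, C33, C32, C30, C5) at C2–C34, the bond between the fully substituted ether carbon and the secondary carbinol whose oxygen O35 sits on the H-5 face. A samarium diiodide ketyl/β-alkoxycrotonate cyclisation makes this bond, the seven-membered ring and both new stereocentres at once; the acetate arm left on C2 is later trimmed to the second methyl. The precursor is a ketal-protected cyclohexane with a propanal arm on quaternary C30 and an (E)-crotonate enol ether on O4, drawn from (R)-Wieland–Miescher ketone. The epoxy-hydroazulene half is made separately and joined at C12–C13 by radical conjugate addition.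

Key step: step 7

Remark on numbering and supply: atom labels (C2, O4 … O35) follow the order of the target SMILES; (R)-Wieland–Miescher ketone (1) and (R)-4-(tert-butyldimethylsilyloxy)cyclopent-2-en-1-one (17) are assumed to be bought as single enantiomers.
Remark on design: C5 and C30 are taken from 1 because the oxepane must be trans-fused (O4 cis to the C30 methyl, trans to C32), which is the relationship that hydride reduction of 1 delivers. The aldehyde is unveiled from a Weinreb amide so that neither the ketal nor the enol ether meets acid. The C34 hydroxyl is carried free after the key step.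

Step 1
Reactants: 1 (R)-Wieland–Miescher ketone
Product: 2 (4aR,5R)-5-hydroxy-4a-methyl-4,4a,5,6,7,8-hexahydronaphthalen-2(3H)-one
Conditions: NaBH4 (0.3 equiv), EtOH, −10 °C
Reagents that add atoms: none
Why: Chemoselective borohydride reduction of the saturated ketone beside the enone, with hydride entering anti to the angular methyl, so that the C5 hydroxyl (R) ends cis to the C30 methyl.

Step 2
Reactants: 2 (4aR,5R)-hydroxy enone
Product: 4 (4aS,8aR)-4a-methyloctahydro-2H-chromene-2,5-dione, via hydroxy keto acid 3 (not isolated)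
Conditions: O3, EtOAc–AcOH, −40 °C; 30% H2O2, rt; then TsOH (cat.), PhMe, 80 °C
Reagents that add atoms: ozone [O-][O+]=O; hydrogen peroxide OO
Why: Oxidative ozonolysis of the enone excises its α-carbon as formic acid and leaves the C11 ketone and the C34 acid, and the δ-hydroxy acid then lactonises under acid, which avoids base-induced retro-aldol cleavage of the β-hydroxy ketone.

Step 3
Reactants: 4 trans-fused keto lactone
Product: 5 C11 ethylene ketal of lactone 4 (spiro-dioxolane lactone)
Conditions: TMSOCH2CH2OTMS, TMSOTf (5 mol%), CH2Cl2, −78 → −20 °C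
Reagents that add atoms: 1,2-bis(trimethylsilyloxy)ethane C[Si](C)(C)OCCO[Si](C)(C)C
Why: Aprotic silyl-transfer ketalisation should convert even the ketone next to the quaternary carbon into its dioxolane without touching the lactone.

Step 4
Reactants: 5 ketal lactone
Product: 6 3-[(6S,7R)-7-hydroxy-6-methyl-1,4-dioxaspiro[4.5]decan-6-yl]-N-methoxy-N-methylpropanamide
Conditions: MeNH(OMe)·HCl, i-PrMgCl, THF, −20 → 0 °C
Reagents that add atoms: N,O-dimethylhydroxylamine hydrochloride CNOC.Cl
Why: Lactone aminolysis by the chloromagnesium amide (Weinreb amide formation) stores C34 at the aldehyde oxidation level and frees the C5 hydroxyl in one operation.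

Step 5
Reactants: 6 hydroxy Weinreb amide; 7 ethyl but-2-ynoate
Product: 8 (E)-β-alkoxycrotonate Weinreb amide (ethyl (E)-3-alkoxybut-2-enoate on O4)
Conditions: PMe3 (0.5 equiv), CH2Cl2, rt
Reagents that add atoms: none
Why: Phosphine-catalysed oxa-Michael addition of the alcohol to the ynoate gives the thermodynamically preferred (E)-enol ether, and trimethylphosphine is chosen because the carbinol is neopentylic.

Step 6
Reactants: 8 crotonate Weinreb amide
Product: 9 ethyl (E)-3-{[(6S,7R)-6-methyl-6-(3-oxopropyl)-1,4-dioxaspiro[4.5]decan-7-yl]oxy}but-2-enoate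
Conditions: DIBAL-H (1.2 equiv), THF, −78 °C; Rochelle salt
Reagents that add atoms: none
Why: Weinreb amide reduction stops at the chelated hemiaminal and gives the aldehyde on work-up, while the vinylogous carbonate and the ketal are inert at −78 °C.

Step 7
Reactants: 9 aldehyde β-alkoxycrotonate
Product: 10 trans-fused oxepane hydroxy ester (CH2CO2Et and CH3 on C2, OH on C34, C11 ketal; 2S,5R,30S,34R in target numbering)
Conditions: SmI2 (3 equiv), MeOH (3 equiv), THF, 0 °C
Reagents that add atoms: none
Why: Single-electron transfer from SmI2 to the C34 aldehyde gives a samarium ketyl that, held in a chelate with the crotonate carbonyl, adds to the β-carbon C2; the α-ester radical is then reduced to the samarium enolate and protonated by methanol. The closest known reaction type is the SmI2-mediated reductive cyclisation of aldehydes onto β-alkoxyacrylates used for trans-fused cyclic ethers, here in its β-methyl (crotonate) form. The oxepane (O4, C2, C34, C33, C32, C30, C5) closes in a 7-exo-trig mode. At C2 the chair-like chelate keeps the CH2CO2Et arm pseudo-equatorial and syn to C6 across O4 while the methyl takes the axial site; at C34 the Sm–O bond is locked anti to that arm, so O35 ends trans to the arm and on the H-5 face. The step needs the C34 configuration relative to the fixed C5/C30 pair, secured by the equatorial O4 and C32 on the cyclohexane, the (E)-enoate and the chelate, and it needs reduction of the aldehyde in preference to the enoate, secured by the aldehyde's much lower reduction potential.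

Step 8
Reactants: 10 oxepane hydroxy ester
Product: 11 oxepane hydroxy acid (CH2CO2H on C2)
Conditions: LiOH·H2O, THF–MeOH–H2O, rt; 1 M HCl to pH 5, 0 °C
Reagents that add atoms: lithium hydroxide [Li+].[OH-]
Why: Ester saponification, after which the acid is isolated by brief cold acidification that the ketal tolerates; the trans hydroxy acid should not lactonise readily.

Step 9
Reactants: 11 oxepane hydroxy acid
Product: 12 2,2-dimethyl oxepanol ketal (gem-dimethyl at C2, free C34–OH)
Conditions: 9-mesityl-10-phenylacridinium BF4 (5 mol%), PhSSPh (10 mol%), i-Pr2NEt (0.2 equiv), CF3CH2OH, 450 nm, rt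
Reagents that add atoms: none
Why: Photoredox hydrodecarboxylation, in which the carboxylate is oxidised by the excited acridinium, loses CO2 and the primary radical takes hydrogen from thiophenol, turns the acetate arm into the second C2 methyl.

Step 10
Reactants: 12 oxepanol ketal
Product: 13 oxepanol ketone (C11 ketone)
Conditions: PPTS, acetone–H2O, 55 °C
Reagents that add atoms: water O
Why: Acid-catalysed ketal hydrolysis, safe here because the β-alkoxy ketone cannot eliminate across the quaternary C30.

Step 11
Reactants: 13 oxepanol ketone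
Product: 14 exocyclic alkene (C11=C12H2)
Conditions: Ph3PCH3Br, KOt-Bu, PhMe, 90 °C
Reagents that add atoms: methyltriphenylphosphonium bromide C[P+](c1ccccc1)(c1ccccc1)c1ccccc1.[Br-]
Why: Wittig methylenation with the salt-free ylide at elevated temperature, conditions suited to ketones flanked by a quaternary carbon, brings in C12.

Step 12
Reactants: 14 exocyclic alkene
Product: 15 allylic alcohol (C8–OH, either C8 epimer)
Conditions: SeO2 (0.3 equiv), t-BuOOH, CH2Cl2, rt
Reagents that add atoms: tert-butyl hydroperoxide CC(C)(C)OO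
Why: Selenium dioxide allylic hydroxylation (ene reaction then [2,3] shift) can occur only at C8 because the other allylic carbon C30 has no hydrogen, and the C8 configuration is lost in the next step.

Step 13
Reactants: 15 allylic alcohol
Product: 16 α-methylene ketone (C8 ketone, C11=C12H2, free C34–OH)
Conditions: MnO2, CH2Cl2, rt
Reagents that add atoms: none
Why: Manganese dioxide oxidises only the allylic C8 carbinol and leaves the saturated C34 carbinol.

Step 14
Reactants: 17 (R)-4-(tert-butyldimethylsilyloxy)cyclopent-2-en-1-one; 18 trimethyl(3-methylbut-2-en-1-yl)silane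
Product: 20 (R)-4-(2-methylbut-3-en-2-yl)cyclopent-2-en-1-one, via trans silyloxy ketone 19 (not isolated)
Conditions: TiCl4, CH2Cl2, −78 °C; then DBU, CH2Cl2, 0 °C
Reagents that add atoms: none
Why: Hosomi–Sakurai conjugate allylation with γ-attack of the prenylsilane places the 1,1-dimethylallyl group (C15, C14) trans to the silyloxy group, and E1cB loss of silanol then relays the chirality to C18 of the new enone.

Step 15
Reactants: 20 (R)-4-substituted cyclopentenone
Product: 21 (R)-2-iodo-4-(2-methylbut-3-en-2-yl)cyclopent-2-en-1-one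
Conditions: I2, pyridine–CH2Cl2, 0 °C → rt
Reagents that add atoms: iodine II
Why: α-Iodination of the enone by pyridine conjugate addition, iodination of the enolate and elimination leaves the γ-stereocentre untouched.

Step 16
Reactants: 21 α-iodo enone
Product: 22 (R)-2-methyl-4-(2-methylbut-3-en-2-yl)cyclopent-2-en-1-one
Conditions: Me4Sn, Pd2(dba)3, AsPh3, CuI, NMP, 60 °C
Reagents that add atoms: tetramethylstannane C[Sn](C)(C)C
Why: Stille coupling of the α-iodoenone installs the C22 methyl under base-free conditions that protect the γ-stereocentre from dienolate formation.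

Step 17
Reactants: 22 2-methyl enone
Product: 23 (1S,4R)-2-methyl-4-(2-methylbut-3-en-2-yl)cyclopent-2-en-1-ol
Conditions: NaBH4, CeCl3·7H2O, MeOH, −78 °C
Reagents that add atoms: none
Why: Luche 1,2-reduction with hydride entering anti to the tert-alkyl group at C18 should give the cis (1,4) allylic alcohol.

Step 18
Reactants: 23 cis allylic alcohol; 24 triethyl orthoacetate
Product: 25 ethyl 2-[(1R,5R)-2-methyl-5-(2-methylbut-3-en-2-yl)cyclopent-2-en-1-yl]acetate
Conditions: EtCO2H (cat.), xylene, 140 °C, EtOH distilled off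
Reagents that add atoms: none
Why: Johnson–Claisen rearrangement, a suprafacial [3,3] shift, transfers chirality from C20–O to C24, puts the acetate arm (C25, C26) cis to the C18 substituent and leaves the C20=C21 trisubstituted alkene.

Step 19
Reactants: 25 cyclopentenyl acetate
Product: 26 epoxy ester (C20–C21 epoxide anti to both side chains)
Conditions: mCPBA, NaHCO3, CH2Cl2, 0 °C
Reagents that add atoms: 3-chloroperbenzoic acid OOC(=O)c1cccc(Cl)c1
Why: Prilezhaev epoxidation takes the electron-rich trisubstituted alkene in preference to the terminal vinyl and occurs on the face opposite the two cis side chains.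

Step 20
Reactants: 26 epoxy ester
Product: 27 (1R,2R,3R)-2-(2-hydroxyethyl)-1-methyl-3-(2-methylbut-3-en-2-yl)cyclopentan-1-ol
Conditions: LiAlH4, THF, 0 °C → rt
Reagents that add atoms: none
Why: Hydride opens the epoxide at the less substituted C20 in SN2 fashion, giving the C21 tertiary alcohol with its oxygen anti to the side chains, and also reduces the ester to the C26 primary alcohol.

Step 21
Reactants: 27 diol
Product: 28 2-[(1R,2R,5R)-2-hydroxy-2-methyl-5-(2-methylbut-3-en-2-yl)cyclopentyl]acetaldehyde
Conditions: TEMPO (10 mol%), PhI(OAc)2, CH2Cl2, rt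
Reagents that add atoms: none
Why: Oxoammonium oxidation is selective for the primary alcohol, and the trans placement of the tertiary hydroxyl and the acetaldehyde arm disfavours lactol formation.

Step 22
Reactants: 28 hydroxy aldehyde
Product: 29 1-[(1R,2R,5R)-2-hydroxy-2-methyl-5-(2-methylbut-3-en-2-yl)cyclopentyl]-3-methylbut-3-en-2-ol (both C26 epimers)
Conditions: isopropenylmagnesium bromide (3 equiv), THF, −78 → 0 °C
Reagents that add atoms: isopropenylmagnesium bromide CC(=C)[Mg]Br
Why: Grignard addition to the aldehyde brings in C28 and C29; C26 is not controlled here and is corrected in steps 24 and 25.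

Step 23
Reactants: 29 dienediol
Product: 30 (1R,3aR,8aR)-1,4,4,6-tetramethyl-1,2,3,3a,4,7,8,8a-octahydroazulene-1,7-diol (both C26 epimers)
Conditions: Hoveyda–Grubbs II (10 mol%), PhMe (high dilution), 80 °C
Reagents that add atoms: none
Why: Ring-closing metathesis between the vinyl and isopropenyl groups, held cis on the cyclopentane, should close the trisubstituted cycloheptene (C14=C28) with loss of ethene.

Step 24
Reactants: 30 cycloheptenol
Product: 31 (1R,3aR,8aR)-1-hydroxy-1,4,4,6-tetramethyl-2,3,3a,4,8,8a-hexahydroazulen-7(1H)-one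
Conditions: Dess–Martin periodinane, NaHCO3, CH2Cl2, 0 °C → rt
Reagents that add atoms: none
Why: Oxidation of the secondary allylic alcohol to the enone converges both C26 epimers; the tertiary alcohol is inert.

Step 25
Reactants: 31 cycloheptenone
Product: 32 (1R,3aR,7S,8aR)-1,4,4,6-tetramethyl-1,2,3,3a,4,7,8,8a-octahydroazulene-1,7-diol
Conditions: (R)-Me-CBS (0.5 equiv), BH3·SMe2, THF, −30 °C
Reagents that add atoms: none
Why: Corey–Bakshi–Shibata reduction, in which the oxazaborolidine treats the α-methyl alkenyl side as the large group and the C25 methylene as the small one, sets C26 (S) with the hydroxyl on the face of the cyclopentane carbons.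

Step 26
Reactants: 32 allylic alcohol
Product: 33 C26 (tributylstannyl)methyl ether of 32
Conditions: KH (1.2 equiv), 18-crown-6 (cat.), Bu3SnCH2I, THF, 0 °C → rt
Reagents that add atoms: tributyl(iodomethyl)stannane CCCC[Sn](CI)(CCCC)CCCC
Why: Williamson etherification of the secondary allylic alkoxide, which is far less hindered than the tertiary one.

Step 27
Reactants: 33 stannylmethyl ether
Product: 34 (1R,3aR,5S,8aR)-5-(hydroxymethyl)-1,4,4,6-tetramethyl-1,2,3,3a,4,5,8,8a-octahydroazulen-1-ol
Conditions: n-BuLi (2.5 equiv), THF, −78 °C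
Reagents that add atoms: none
Why: Wittig–Still [2,3] rearrangement after tin–lithium exchange delivers the CH2OH carbon (C13) suprafacially to C14 on the face of the C26–O bond and moves the alkene to C26=C28.

Step 28
Reactants: 34 homoallylic alcohol
Product: 35 epoxy alcohol (C26–C28 epoxide with the oxirane oxygen cis to the CH2OH group)
Conditions: VO(acac)2 (5 mol%), t-BuOOH, CH2Cl2, 0 °C → rt
Reagents that add atoms: tert-butyl hydroperoxide CC(C)(C)OO
Why: Vanadium-catalysed epoxidation directed by the homoallylic hydroxyl delivers oxygen to the alkene face syn to C13, which fixes C26 and C28 relative to C14.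

Step 29
Reactants: 35 epoxy alcohol
Product: 36 epoxy iodide (C13–I)
Conditions: I2, PPh3, imidazole, CH2Cl2, 0 °C → rt
Reagents that add atoms: iodine II
Why: Appel-type iodination of the primary alcohol under imidazole-buffered conditions leaves the tertiary alcohol and the epoxide alone.

Step 30
Reactants: 16 α-methylene ketone (1.5 equiv); 36 epoxy iodide
Product: 37 coupled C8 ketone (C12–C13 bond formed; C11–H axial, side chain equatorial)
Conditions: (TMS)3SiH (slow addition), AIBN, PhH, 80 °C
Reagents that add atoms: none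
Why: Giese reaction in which the silyl radical abstracts iodine, the primary C13 radical adds to the unsubstituted methylene C12 and the α-keto radical at C11 takes hydrogen anti to the axial C31 methyl, giving the equatorial side chain that is also the thermodynamically preferred epimer.

Step 31
Reactants: 37 coupled ketone
Product: 38 target CNP0216138.1
Conditions: MeMgBr (excess), THF–Et2O, −78 → 0 °C
Reagents that add atoms: methylmagnesium bromide C[Mg]Br
Why: Grignard addition to the C8 ketone from the equatorial direction, away from the 1,3-related axial C31 methyl, should give the axial tertiary alcohol with the equatorial methyl; the hindered trisubstituted epoxide is not attacked at low temperature.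

Compound list
1 | (R)-Wieland–Miescher ketone [(8aR)-8a-methyl-3,4,8,8a-tetrahydronaphthalene-1,6(2H,7H)-dione] | C[C@@]12CCC(=O)C=C1CCCC2=O | starting material
2 | (4aR,5R)-5-hydroxy-4a-methyl-4,4a,5,6,7,8-hexahydronaphthalen-2(3H)-one | C[C@@]12CCC(=O)C=C1CCC[C@H]2O | intermediate
3 | 3-[(1S,2R)-2-hydroxy-1-methyl-6-oxocyclohexyl]propanoic acid | O[C@@H]1CCCC(=O)[C@@]1(C)CCC(=O)O | intermediate
4 | (4aS,8aR)-4a-methyloctahydro-2H-chromene-2,5-dione | O1[C@@H]2CCCC(=O)[C@@]2(C)CCC1=O | intermediate
5 | C11 ethylene ketal of 4 (spiro-dioxolane lactone) | O1[C@@H]2CCCC3(OCCO3)[C@@]2(C)CCC1=O | intermediate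
6 | 3-[(6S,7R)-7-hydroxy-6-methyl-1,4-dioxaspiro[4.5]decan-6-yl]-N-methoxy-N-methylpropanamide | O[C@@H]1CCCC2(OCCO2)[C@@]1(C)CCC(=O)N(C)OC | intermediate
7 | ethyl but-2-ynoate | CCOC(=O)C#CC | starting material
8 | ethyl (E)-3-alkoxybut-2-enoate on O4 of 6 (crotonate Weinreb amide) | CCOC(=O)/C=C(\C)O[C@@H]1CCCC2(OCCO2)[C@@]1(C)CCC(=O)N(C)OC | intermediate
9 | ethyl (E)-3-{[(6S,7R)-6-methyl-6-(3-oxopropyl)-1,4-dioxaspiro[4.5]decan-7-yl]oxy}but-2-enoate | CCOC(=O)/C=C(\C)O[C@@H]1CCCC2(OCCO2)[C@@]1(C)CCC=O | intermediate
10 | trans-fused oxepane hydroxy ester (2S,5R,30S,34R in target numbering) | CCOC(=O)C[C@]1(C)O[C@@H]2CCCC3(OCCO3)[C@@]2(C)CC[C@H]1O | intermediate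
11 | oxepane hydroxy acid | OC(=O)C[C@]1(C)O[C@@H]2CCCC3(OCCO3)[C@@]2(C)CC[C@H]1O | intermediate
12 | 2,2-dimethyl oxepanol ketal | CC1(C)O[C@@H]2CCCC3(OCCO3)[C@@]2(C)CC[C@H]1O | intermediate
13 | oxepanol C11 ketone | CC1(C)O[C@@H]2CCCC(=O)[C@@]2(C)CC[C@H]1O | intermediate
14 | C11 exo-methylene oxepanol | CC1(C)O[C@@H]2CCCC(=C)[C@@]2(C)CC[C@H]1O | intermediate
15 | C8 allylic alcohol (C8 epimers) | CC1(C)O[C@@H]2CCC(O)C(=C)[C@@]2(C)CC[C@H]1O | intermediate
16 | α-methylene C8 ketone | CC1(C)O[C@@H]2CCC(=O)C(=C)[C@@]2(C)CC[C@H]1O | intermediate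
17 | (R)-4-(tert-butyldimethylsilyloxy)cyclopent-2-en-1-one | O=C1C=C[C@H](O[Si](C)(C)C(C)(C)C)C1 | starting material
18 | trimethyl(3-methylbut-2-en-1-yl)silane | CC(C)=CC[Si](C)(C)C | starting material
19 | (3S,4R)-4-(tert-butyldimethylsilyloxy)-3-(2-methylbut-3-en-2-yl)cyclopentan-1-one | O=C1C[C@@H](C(C)(C)C=C)[C@H](O[Si](C)(C)C(C)(C)C)C1 | intermediate
20 | (R)-4-(2-methylbut-3-en-2-yl)cyclopent-2-en-1-one | O=C1C=C[C@H](C(C)(C)C=C)C1 | intermediate
21 | (R)-2-iodo-4-(2-methylbut-3-en-2-yl)cyclopent-2-en-1-one | O=C1C(I)=C[C@H](C(C)(C)C=C)C1 | intermediate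
22 | (R)-2-methyl-4-(2-methylbut-3-en-2-yl)cyclopent-2-en-1-one | O=C1C(C)=C[C@H](C(C)(C)C=C)C1 | intermediate
23 | (1S,4R)-2-methyl-4-(2-methylbut-3-en-2-yl)cyclopent-2-en-1-ol | O[C@@H]1C(C)=C[C@H](C(C)(C)C=C)C1 | intermediate
24 | triethyl orthoacetate | CC(OCC)(OCC)OCC | starting material
25 | ethyl 2-[(1R,5R)-2-methyl-5-(2-methylbut-3-en-2-yl)cyclopent-2-en-1-yl]acetate | CCOC(=O)C[C@H]1C(C)=CC[C@H]1C(C)(C)C=C | intermediate
26 | C20–C21 epoxide of 25 (oxygen anti to both side chains) | CCOC(=O)C[C@H]1[C@]2(C)O[C@@H]2C[C@H]1C(C)(C)C=C | intermediate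
27 | (1R,2R,3R)-2-(2-hydroxyethyl)-1-methyl-3-(2-methylbut-3-en-2-yl)cyclopentan-1-ol | OCC[C@H]1[C@](C)(O)CC[C@H]1C(C)(C)C=C | intermediate
28 | 2-[(1R,2R,5R)-2-hydroxy-2-methyl-5-(2-methylbut-3-en-2-yl)cyclopentyl]acetaldehyde | O=CC[C@H]1[C@](C)(O)CC[C@H]1C(C)(C)C=C | intermediate
29 | 1-[(1R,2R,5R)-2-hydroxy-2-methyl-5-(2-methylbut-3-en-2-yl)cyclopentyl]-3-methylbut-3-en-2-ol (C26 epimers) | C=C(C)C(O)C[C@H]1[C@](C)(O)CC[C@H]1C(C)(C)C=C | intermediate
30 | (1R,3aR,8aR)-1,4,4,6-tetramethyl-1,2,3,3a,4,7,8,8a-octahydroazulene-1,7-diol (C26 epimers) | CC1=CC(C)(C)[C@@H]2CC[C@@](C)(O)[C@@H]2CC1O | intermediate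
31 | (1R,3aR,8aR)-1-hydroxy-1,4,4,6-tetramethyl-2,3,3a,4,8,8a-hexahydroazulen-7(1H)-one | CC1=CC(C)(C)[C@@H]2CC[C@@](C)(O)[C@@H]2CC1=O | intermediate
32 | (1R,3aR,7S,8aR)-1,4,4,6-tetramethyl-1,2,3,3a,4,7,8,8a-octahydroazulene-1,7-diol | CC1=CC(C)(C)[C@@H]2CC[C@@](C)(O)[C@@H]2C[C@@H]1O | intermediate
33 | C26 (tributylstannyl)methyl ether of 32 | CC1=CC(C)(C)[C@@H]2CC[C@@](C)(O)[C@@H]2C[C@@H]1OC[Sn](CCCC)(CCCC)CCCC | intermediate
34 | (1R,3aR,5S,8aR)-5-(hydroxymethyl)-1,4,4,6-tetramethyl-1,2,3,3a,4,5,8,8a-octahydroazulen-1-ol | OC[C@@H]1C(C)(C)[C@@H]2CC[C@@](C)(O)[C@@H]2CC=C1C | intermediate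
35 | C26–C28 epoxide of 34 (oxirane oxygen cis to CH2OH) | OC[C@@H]1C(C)(C)[C@@H]2CC[C@@](C)(O)[C@@H]2C[C@@H]2O[C@@]21C | intermediate
36 | C13 iodide of 35 | IC[C@@H]1C(C)(C)[C@@H]2CC[C@@](C)(O)[C@@H]2C[C@@H]2O[C@@]21C | intermediate
37 | coupled C8 ketone (C11 side chain equatorial) | CC1(C)O[C@@H]2CCC(=O)[C@H](CC[C@@H]3C(C)(C)[C@@H]4CC[C@@](C)(O)[C@@H]4C[C@@H]4O[C@@]43C)[C@@]2(C)CC[C@H]1O | intermediate
38 | CNP0216138.1 | CC1(C)O[C@@H]2CC[C@](C)(O)[C@H](CC[C@@H]3C(C)(C)[C@@H]4CC[C@@](C)(O)[C@@H]4C[C@@H]4O[C@@]43C)[C@@]2(C)CC[C@H]1O | target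

Total step count: 31.
Longest linear sequence: 18 steps (17 → 38: steps 14–29, then 30 and 31). The other branch runs 15 steps (steps 1–13, then 30 and 31).

Steps most likely to fail

Step 23 (ring-closing metathesis). The ruthenium carbene may fail to load onto either hindered olefin (a vinyl group on a quaternary carbon, a 1,1-disubstituted allylic carbinol), so that catalyst decay or oligomerisation outruns ring closure. The fallback closes the ring by a chromium-mediated carbonyl addition instead of metathesis and sets out from diol 27. Ozonolysis of its only alkene (O3, CH2Cl2–MeOH, −78 °C; PPh3) would give the neopentyl aldehyde F4. Stork–Zhao olefination with (1-iodoethylidene)triphenylphosphorane would give the (Z)-iodoalkene F5. Oxidation of the primary alcohol (TEMPO, PhI(OAc)2) would give the iodo aldehyde F6. An intramolecular Nozaki–Hiyama–Kishi reaction (CrCl2, NiCl2 cat., DMSO) would then form C26–C28 and return to cycloheptenol 30.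

Step 30 (radical union of the two halves). With the partners near equimolar, the primary radical may be reduced by the silane before it adds, or the α-methylene ketone may oligomerise. The fallback replaces the intermolecular radical addition by an ester tether and a sigmatropic C–C bond formation, and sets out from enone 16 and allylic alcohol 32. Mukaiyama–Michael addition of the silyl ketene acetal of methyl acetate to 16 would give the keto ester F7, and saponification the keto acid F8. Esterification with 32 (EDC, DMAP; the hindered C34 hydroxyl should not compete) would give the allylic ester F9. Ireland–Claisen rearrangement (LDA, TMSCl, THF, −78 → 60 °C) would form C13–C14 with chirality transfer from C26 and give the acid F10. Iodolactonisation (I2, NaHCO3, MeCN–H2O) would give the cis-fused iodolactone F11, with the lactone oxygen on C28 syn to C13. Aqueous LiOH would open the lactone and close the oxirane to give the epoxy acid F12. Photoredox hydrodecarboxylation under the conditions of step 9 would then return to ketone 37.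

Step 7 (key cyclisation). Addition of the ketyl to the fully substituted β-carbon may be slow enough for simple reduction of the aldehyde or pinacol coupling to compete. The fallback uses a β-alkoxyvinyl sulfoxide as radical acceptor and desulfurisation in place of decarboxylation, and sets out from alcohol 6. Base-catalysed addition to 1-(p-tolylsulfinyl)prop-1-yne would give the vinyl sulfoxide F1. DIBAL-H would give the aldehyde F2. SmI2 with MeOH would give the cyclised hydroxy sulfoxide F3. Raney nickel would remove the sulfur and give the gem-dimethyl oxepanol 12, rejoining the route after step 9.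

Further compounds
F1 | step 7 | (E)-β-alkoxyvinyl p-tolyl sulfoxide Weinreb amide (sulfur epimers) | Cc1ccc(cc1)S(=O)/C=C(\C)O[C@@H]1CCCC2(OCCO2)[C@@]1(C)CCC(=O)N(C)OC
F2 | step 7 | (E)-β-alkoxyvinyl p-tolyl sulfoxide aldehyde (sulfur epimers) | Cc1ccc(cc1)S(=O)/C=C(\C)O[C@@H]1CCCC2(OCCO2)[C@@]1(C)CCC=O
F3 | step 7 | oxepane hydroxy sulfoxide (sulfur epimers) | Cc1ccc(cc1)S(=O)C[C@]1(C)O[C@@H]2CCCC3(OCCO3)[C@@]2(C)CC[C@H]1O
F4 | step 23 | 2-[(1R,2R,3R)-3-hydroxy-2-(2-hydroxyethyl)-3-methylcyclopentyl]-2-methylpropanal | OCC[C@H]1[C@](C)(O)CC[C@H]1C(C)(C)C=O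
F5 | step 23 | (Z)-iodoalkene diol | OCC[C@H]1[C@](C)(O)CC[C@H]1C(C)(C)/C=C(/C)I
F6 | step 23 | (Z)-iodoalkene hydroxy aldehyde | O=CC[C@H]1[C@](C)(O)CC[C@H]1C(C)(C)/C=C(/C)I
F7 | step 30 | C8 keto methyl ester (methyl 3-substituted propanoate on C11) | CC1(C)O[C@@H]2CCC(=O)[C@H](CCC(=O)OC)[C@@]2(C)CC[C@H]1O
F8 | step 30 | C8 keto acid | CC1(C)O[C@@H]2CCC(=O)[C@H](CCC(=O)O)[C@@]2(C)CC[C@H]1O
F9 | step 30 | allylic ester of F8 with 32 (through the C26 oxygen) | CC1(C)O[C@@H]2CCC(=O)[C@H](CCC(=O)O[C@H]3C[C@H]4[C@](C)(O)CC[C@H]4C(C)(C)C=C3C)[C@@]2(C)CC[C@H]1O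
F10 | step 30 | Ireland–Claisen acid (CO2H on C13, C13 epimers) | CC1(C)O[C@@H]2CCC(=O)[C@H](CC(C(=O)O)[C@@H]3C(C)(C)[C@@H]4CC[C@@](C)(O)[C@@H]4CC=C3C)[C@@]2(C)CC[C@H]1O
F11 | step 30 | cis-fused iodolactone (C13 epimers) | CC1(C)O[C@@H]2CCC(=O)[C@H](CC5C(=O)O[C@@]6(C)[C@H](I)C[C@H]7[C@](C)(O)CC[C@H]7C(C)(C)[C@@H]56)[C@@]2(C)CC[C@H]1O
F12 | step 30 | epoxy acid (CO2H on C13, C13 epimers) | CC1(C)O[C@@H]2CCC(=O)[C@H](CC(C(=O)O)[C@@H]3C(C)(C)[C@@H]4CC[C@@](C)(O)[C@@H]4C[C@@H]4O[C@@]43C)[C@@]2(C)CC[C@H]1O
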